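The five-membered ring is opened at C2–C3 and the ethylidene methyl is removed. In the forward sense, zerovalent nickel joins an ethynyl group on C3a to an aldehyde at C2 while ZnMe2 delivers methyl to the alkyne terminus. One operation therefore closes the cyclopentane onto the cyclohexane and fixes the C3 ethylidene with its methyl on the C2 side. The feature exploited is the trans-vicinal pair on the six-membered ring, C3a–C≡CH and C7a–CH(OSiR3)–CHO, whose arm already holds the C1 oxygen in its final configuration. The precursor is built from (R)-cryptone; oxidation at C2 and two esterifications finish the target.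

Key step: step 10

Remarks on the chemistry (one line each):
- Labels: all ring atoms carry the hydrindane labels of the target (C1 and C6 acyloxy carbons, C2 ketone, C3 ethylidene carbon, C3a and C7a fusion carbons, C4 isopropyl carbon, C7 methylidene carbon).
- Reading of the target: (1R,3aR,4R,6S,7aS), trans-fused; the C1 ester is the (2R)-2-methylbutanoate and the C6 ester the (2E)-3-methylpent-2-enoate.
- The C7a/C1 pair is a syn-aldol array, so the glyoxylate is added through an open transition state and not through a closed enolate chair, which would give the C1 epimer.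
- Protecting groups: triisopropylsilyl on the C1 oxygen and tert-butyldimethylsilyl on the C6 oxygen, so that C6 is unmasked first by acid and C1 last by fluoride, and so that the C1 silyl group does not shift to the C2 alkoxide in the key step.
- Assumption: (2R)-2-methylbutanoic acid and (2E)-3-methylpent-2-enoic acid are bought as single isomers.

Step 1
Reactants: 1 3-methylbutanal; 2 but-3-en-2-one
Product: 4 (4R)-4-(propan-2-yl)cyclohex-2-en-1-one, via (R)-5-oxo-2-(propan-2-yl)hexanal 3 (not isolated)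
Conditions: (2R)-2-[methoxy(diphenyl)methyl]pyrrolidine (5 mol%), ethyl 3,4-dihydroxybenzoate (20 mol%), neat, 4 °C; then KOH (aq), Bu4NOH (cat.), Et2O/THF, reflux
Reagents that add atoms: none
Why: An enamine-mediated organocatalytic Michael addition sets C4, the bulky arm of the (R)-pyrrolidine screening one enamine face so that the (R)-aldehyde is expected, and a base-mediated intramolecular aldol condensation (Robinson-type annulation) then closes the enone without touching that centre.

Step 2
Reactants: 4 (4R)-4-(propan-2-yl)cyclohex-2-en-1-one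
Product: 8 (4R,6S)-6-hydroxy-4-(propan-2-yl)cyclohex-2-en-1-one, via lithium dienolate 5 (not isolated), via trimethylsilyl dienol ether 6 (not isolated), via 6-trimethylsilyloxy enone 7 (not isolated)
Conditions: LiN(iPr)2, THF, −78 °C; Me3SiCl; then mCPBA, NaHCO3, CH2Cl2/hexane, −20 → 0 °C; then 1 M HCl, THF, 0 °C
Reagents that add atoms: 3-chloroperoxybenzoic acid (mCPBA), O=C(OO)c1cccc(Cl)c1
Why: Rubottom oxidation, in which kinetic C6 deprotonation gives the cross-conjugated silyl dienol ether, its electron-rich C6=C7 bond is epoxidised on the face anti to the pseudoequatorial C4 isopropyl group (axial entry at C6), and silyl shift with hydrolysis should leave the C6 hydroxyl trans to isopropyl (6S).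

Step 3
Reactants: 8 (4R,6S)-6-hydroxy-4-(propan-2-yl)cyclohex-2-en-1-one
Product: 9 (4R,6S)-6-[(tert-butyldimethylsilyl)oxy]-4-(propan-2-yl)cyclohex-2-en-1-one
Conditions: TBSOTf, 2,6-lutidine, CH2Cl2, −78 °C
Reagents that add atoms: tert-butyldimethylsilyl trifluoromethanesulfonate (TBSOTf), CC(C)(C)[Si](C)(C)OS(=O)(=O)C(F)(F)F
Why: O-Silylation of a secondary α-hydroxy ketone with a silyl triflate and a hindered pyridine is fast at low temperature and should not epimerise C6.

Step 4
Reactants: 9 (4R,6S)-6-[(tert-butyldimethylsilyl)oxy]-4-(propan-2-yl)cyclohex-2-en-1-one; 10 ethynyltrimethylsilane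
Product: 13 tert-butyl({(3R,4R,6S)-6-[(tert-butyldimethylsilyl)oxy]-4-(propan-2-yl)-3-[(trimethylsilyl)ethynyl]cyclohex-1-en-1-yl}oxy)dimethylsilane, via lithium (trimethylsilyl)acetylide 11 (not isolated), via [(trimethylsilyl)ethynyl]zinc bromide 12 (not isolated)
Conditions: 10, n-BuLi, THF, −78 °C; ZnBr2, 0 °C; then 9, TBSOTf, Et2O/THF, −40 °C
Reagents that add atoms: tert-butyldimethylsilyl trifluoromethanesulfonate (TBSOTf), CC(C)(C)[Si](C)(C)OS(=O)(=O)C(F)(F)F
Why: Silyl-triflate-promoted conjugate addition of an alkynylzinc halide to a cyclohexenone, in which the alkynyl group should enter C3a anti to the adjacent C4 isopropyl group (3a,4-trans) and the enolate is captured regiospecifically as the C7–C7a silyl enol ether.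

Step 5
Reactants: 13 the silyl enol ether of step 4; 14 ethyl glyoxylate
Product: 15 ethyl (2R)-2-{(1R,3S,5R,6R)-3-[(tert-butyldimethylsilyl)oxy]-2-oxo-5-(propan-2-yl)-6-[(trimethylsilyl)ethynyl]cyclohexyl}-2-hydroxyacetate
Conditions: 14 (freshly cracked), TiCl4, CH2Cl2, −78 °C; aq. NaHCO3
Reagents that add atoms: none
Why: Mukaiyama aldol addition through an open transition state, in which the electrophile should reach C7a on the face away from the C3a alkynyl and the pseudoaxial C6 silyloxy groups, and the TiCl4-chelated glyoxylate should lie antiperiplanar to the enol double bond with its chelate ring over the C7a hydrogen, giving the syn adduct (1R).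

Step 6
Reactants: 15 the aldol adduct of step 5
Product: 16 ethyl (2R)-2-{(1R,3S,5R,6R)-3-[(tert-butyldimethylsilyl)oxy]-2-oxo-5-(propan-2-yl)-6-[(trimethylsilyl)ethynyl]cyclohexyl}-2-{[tri(propan-2-yl)silyl]oxy}acetate
Conditions: TIPSOTf, 2,6-lutidine, CH2Cl2, 0 °C → rt
Reagents that add atoms: tri(propan-2-yl)silyl trifluoromethanesulfonate (TIPSOTf), CC(C)[Si](C(C)C)(C(C)C)OS(=O)(=O)C(F)(F)F
Why: Triflate-mediated O-silylation works on hindered α-hydroxy esters without a base strong enough for retro-aldol cleavage or β-elimination, and the bulky silyl group is chosen at C1 because it resists O-to-O shift and outlasts the C6 silyl ether under acid.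

Step 7
Reactants: 16 the bis-silyl keto ester of step 6
Product: 17 ethyl (2R)-2-{(1S,3S,5R,6R)-3-[(tert-butyldimethylsilyl)oxy]-2-methylidene-5-(propan-2-yl)-6-[(trimethylsilyl)ethynyl]cyclohexyl}-2-{[tri(propan-2-yl)silyl]oxy}acetate
Conditions: Zn, CH2Br2, TiCl4, THF/CH2Cl2, 0 °C → rt
Reagents that add atoms: dibromomethane, BrCBr
Why: Takai–Lombardo methylenation is non-basic and selective for ketones over esters, so the β-silyloxy ketone should be converted without elimination or epimerisation at C6 or C7a.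

Step 8
Reactants: 17 the methylidene ester of step 7
Product: 18 ethyl (2R)-2-{(1S,3S,5R,6R)-3-[(tert-butyldimethylsilyl)oxy]-6-ethynyl-2-methylidene-5-(propan-2-yl)cyclohexyl}-2-{[tri(propan-2-yl)silyl]oxy}acetate
Conditions: K2CO3, EtOH, rt
Reagents that add atoms: none
Why: Carbonate-mediated C-desilylation of an alkynylsilane, in which ethanol matches the ethyl ester and the secondary silyl ethers should survive.

Step 9
Reactants: 18 the ethynyl ester of step 8
Product: 19 (2R)-2-{(1S,3S,5R,6R)-3-[(tert-butyldimethylsilyl)oxy]-6-ethynyl-2-methylidene-5-(propan-2-yl)cyclohexyl}-2-{[tri(propan-2-yl)silyl]oxy}acetaldehyde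
Conditions: i-Bu2AlH, CH2Cl2, −78 °C; MeOH, aq. potassium sodium tartrate
Reagents that add atoms: none
Why: Partial reduction of an α-silyloxy ester with i-Bu2AlH stops at the aldehyde because the tetrahedral aluminium hemiacetal is stable at −78 °C, and the non-basic work-up should keep C1 intact.

Step 10
Reactants: 19 the ynal of step 9
Product: 20 (1R,3Z,3aR,4R,6S,7aS)-6-[(tert-butyldimethylsilyl)oxy]-3-ethylidene-7-methylidene-4-(propan-2-yl)-1-{[tri(propan-2-yl)silyl]oxy}octahydro-1H-inden-2-ol (C2 epimers)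
Conditions: Ni(cod)2 (10 mol%), ZnMe2 (3 equiv), THF, 0 °C, slow addition of 19; aq. NH4Cl
Reagents that add atoms: dimethylzinc, C[Zn]C
Why: Zerovalent nickel binds the ethynyl group and the aldehyde and undergoes oxidative cyclization to a fused oxanickelacyclopentene, which forms C2–C3; methyl then passes from zinc to nickel and C–C reductive elimination places it on the former alkyne terminus with retention, hence cis to the new C2–C3 bond. The closest known reaction is the nickel-catalysed alkylative cyclization of 5-hexynals with organozinc reagents, run here without phosphine so that methyl transfer ends the cycle. The five-membered ring closes in the exocyclic (5-exo) sense, the aldehyde carbon bonding to the internal alkyne carbon across the trans-diequatorial C3a and C7a substituents to give the trans-fused hydrindane. The only new stereocentre, C2, is not controlled and need not be, since both carbinol epimers are oxidised to the same ketone, while the Z geometry follows from syn addition within the metallacycle. The step needs cyclization to win over direct methyl addition to the aldehyde, which the intramolecular pairing of alkyne and aldehyde and the slow addition of substrate should secure, and it must leave C1 alone, which the non-basic medium and the bulky, slow-migrating C1 silyl ether should ensure.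

Step 11
Reactants: 20 the allylic alcohols of step 10
Product: 21 (1R,3Z,3aR,4R,6S,7aS)-6-[(tert-butyldimethylsilyl)oxy]-3-ethylidene-7-methylidene-4-(propan-2-yl)-1-{[tri(propan-2-yl)silyl]oxy}octahydro-2H-inden-2-one
Conditions: Dess–Martin periodinane, NaHCO3, CH2Cl2, 0 °C → rt
Reagents that add atoms: none
Why: Dess–Martin oxidation of the allylic alcohol converges both C2 epimers on one enone under buffered conditions that should leave C1 and the alkene geometry alone.

Step 12
Reactants: 21 the bis-silyl enone of step 11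
Product: 22 (1R,3Z,3aR,4R,6S,7aS)-3-ethylidene-6-hydroxy-7-methylidene-4-(propan-2-yl)-1-{[tri(propan-2-yl)silyl]oxy}octahydro-2H-inden-2-one
Conditions: camphorsulfonic acid (cat.), MeOH/CH2Cl2, 0 °C → rt
Reagents that add atoms: none
Why: Acid-catalysed methanolysis of silyl ethers is sensitive to bulk at silicon and to the basicity of the oxygen, so the C6 tert-butyldimethylsilyl ether should cleave while the bulkier C1 silyl ether next to the ketone stays.

Step 13
Reactants: 22 the C6 alcohol of step 12; 23 (2E)-3-methylpent-2-enoic acid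
Product: 24 (1R,3Z,3aR,4R,6S,7aS)-3-ethylidene-7-methylidene-2-oxo-4-(propan-2-yl)-1-{[tri(propan-2-yl)silyl]oxy}octahydro-1H-inden-6-yl (2E)-3-methylpent-2-enoate
Conditions: DCC, DMAP (cat.), CH2Cl2, 0 °C → rt
Reagents that add atoms: none
Why: Steglich esterification acylates the axial C6 alcohol with retention, and catalytic DMAP without added amine should keep γ-deprotonation of the activated enoic acid (E/Z scrambling or deconjugation) to a minimum.

Step 14
Reactants: 24 the C6 ester of step 13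
Product: 25 (1R,3Z,3aR,4R,6S,7aS)-3-ethylidene-1-hydroxy-7-methylidene-2-oxo-4-(propan-2-yl)octahydro-1H-inden-6-yl (2E)-3-methylpent-2-enoate
Conditions: HF·pyridine, pyridine/THF, 0 °C → rt
Reagents that add atoms: none
Why: Fluoride-mediated desilylation is accelerated for a silyl ether flanked by a ketone, and buffered HF·pyridine is not basic enough to epimerise C1 or to cleave the ester.

Step 15
Reactants: 25 the α-ketol of step 14; 26 (2R)-2-methylbutanoic acid
Product: 27 (1R,3Z,3aR,4R,6S,7aS)-3-ethylidene-7-methylidene-1-{[(2R)-2-methylbutanoyl]oxy}-2-oxo-4-(propan-2-yl)octahydro-1H-inden-6-yl (2E)-3-methylpent-2-enoate (target)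
Conditions: DCC, DMAP (cat.), CH2Cl2, 0 °C
Reagents that add atoms: none
Why: Steglich esterification of the α-ketol takes place at oxygen with retention at C1, and an α-alkyl-branched acid should not racemise under carbodiimide activation with catalytic DMAP at 0 °C.

Compound list
1 | 3-methylbutanal | CC(C)CC=O | starting material
2 | but-3-en-2-one | CC(=O)C=C | starting material
3 | (2R)-5-oxo-2-(propan-2-yl)hexanal | O=C[C@@H](C(C)C)CCC(C)=O | intermediate
4 | (4R)-4-(propan-2-yl)cyclohex-2-en-1-one | O=C1C=C[C@@H](C(C)C)CC1 | intermediate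
5 | lithium (4R)-4-(propan-2-yl)cyclohexa-1,5-dien-1-olate | [Li+].[O-]C1=CC[C@H](C(C)C)C=C1 | intermediate
6 | trimethyl{[(4R)-4-(propan-2-yl)cyclohexa-1,5-dien-1-yl]oxy}silane | C[Si](C)(C)OC1=CC[C@H](C(C)C)C=C1 | intermediate
7 | (4R,6S)-4-(propan-2-yl)-6-[(trimethylsilyl)oxy]cyclohex-2-en-1-one | O=C1C=C[C@@H](C(C)C)C[C@@H]1O[Si](C)(C)C | intermediate
8 | (4R,6S)-6-hydroxy-4-(propan-2-yl)cyclohex-2-en-1-one | O=C1C=C[C@@H](C(C)C)C[C@@H]1O | intermediate
9 | (4R,6S)-6-[(tert-butyldimethylsilyl)oxy]-4-(propan-2-yl)cyclohex-2-en-1-one | O=C1C=C[C@@H](C(C)C)C[C@@H]1O[Si](C)(C)C(C)(C)C | intermediate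
10 | ethynyltrimethylsilane | C#C[Si](C)(C)C | starting material
11 | lithium (trimethylsilyl)acetylide | [Li+].[C-]#C[Si](C)(C)C | intermediate
12 | [(trimethylsilyl)ethynyl]zinc bromide | Br[Zn]C#C[Si](C)(C)C | intermediate
13 | tert-butyl({(3R,4R,6S)-6-[(tert-butyldimethylsilyl)oxy]-4-(propan-2-yl)-3-[(trimethylsilyl)ethynyl]cyclohex-1-en-1-yl}oxy)dimethylsilane | CC(C)(C)[Si](C)(C)OC1=C[C@H](C#C[Si](C)(C)C)[C@@H](C(C)C)C[C@@H]1O[Si](C)(C)C(C)(C)C | intermediate
14 | ethyl glyoxylate (ethyl 2-oxoacetate) | CCOC(=O)C=O | starting material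
15 | ethyl (2R)-2-{(1R,3S,5R,6R)-3-[(tert-butyldimethylsilyl)oxy]-2-oxo-5-(propan-2-yl)-6-[(trimethylsilyl)ethynyl]cyclohexyl}-2-hydroxyacetate | O=C1[C@@H]([C@@H](O)C(=O)OCC)[C@H](C#C[Si](C)(C)C)[C@@H](C(C)C)C[C@@H]1O[Si](C)(C)C(C)(C)C | intermediate
16 | ethyl (2R)-2-{(1R,3S,5R,6R)-3-[(tert-butyldimethylsilyl)oxy]-2-oxo-5-(propan-2-yl)-6-[(trimethylsilyl)ethynyl]cyclohexyl}-2-{[tri(propan-2-yl)silyl]oxy}acetate | O=C1[C@@H]([C@@H](O[Si](C(C)C)(C(C)C)C(C)C)C(=O)OCC)[C@H](C#C[Si](C)(C)C)[C@@H](C(C)C)C[C@@H]1O[Si](C)(C)C(C)(C)C | intermediate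
17 | ethyl (2R)-2-{(1S,3S,5R,6R)-3-[(tert-butyldimethylsilyl)oxy]-2-methylidene-5-(propan-2-yl)-6-[(trimethylsilyl)ethynyl]cyclohexyl}-2-{[tri(propan-2-yl)silyl]oxy}acetate | C=C1[C@@H]([C@@H](O[Si](C(C)C)(C(C)C)C(C)C)C(=O)OCC)[C@H](C#C[Si](C)(C)C)[C@@H](C(C)C)C[C@@H]1O[Si](C)(C)C(C)(C)C | intermediate
18 | ethyl (2R)-2-{(1S,3S,5R,6R)-3-[(tert-butyldimethylsilyl)oxy]-6-ethynyl-2-methylidene-5-(propan-2-yl)cyclohexyl}-2-{[tri(propan-2-yl)silyl]oxy}acetate | C=C1[C@@H]([C@@H](O[Si](C(C)C)(C(C)C)C(C)C)C(=O)OCC)[C@H](C#C)[C@@H](C(C)C)C[C@@H]1O[Si](C)(C)C(C)(C)C | intermediate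
19 | (2R)-2-{(1S,3S,5R,6R)-3-[(tert-butyldimethylsilyl)oxy]-6-ethynyl-2-methylidene-5-(propan-2-yl)cyclohexyl}-2-{[tri(propan-2-yl)silyl]oxy}acetaldehyde | C=C1[C@@H]([C@@H](O[Si](C(C)C)(C(C)C)C(C)C)C=O)[C@H](C#C)[C@@H](C(C)C)C[C@@H]1O[Si](C)(C)C(C)(C)C | intermediate
20 | (1R,3Z,3aR,4R,6S,7aS)-6-[(tert-butyldimethylsilyl)oxy]-3-ethylidene-7-methylidene-4-(propan-2-yl)-1-{[tri(propan-2-yl)silyl]oxy}octahydro-1H-inden-2-ol (C2 epimers) | C=C1[C@@H]2[C@H](/C(=C/C)C(O)[C@@H]2O[Si](C(C)C)(C(C)C)C(C)C)[C@@H](C(C)C)C[C@@H]1O[Si](C)(C)C(C)(C)C | intermediate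
21 | (1R,3Z,3aR,4R,6S,7aS)-6-[(tert-butyldimethylsilyl)oxy]-3-ethylidene-7-methylidene-4-(propan-2-yl)-1-{[tri(propan-2-yl)silyl]oxy}octahydro-2H-inden-2-one | C=C1[C@@H]2[C@H](/C(=C/C)C(=O)[C@@H]2O[Si](C(C)C)(C(C)C)C(C)C)[C@@H](C(C)C)C[C@@H]1O[Si](C)(C)C(C)(C)C | intermediate
22 | (1R,3Z,3aR,4R,6S,7aS)-3-ethylidene-6-hydroxy-7-methylidene-4-(propan-2-yl)-1-{[tri(propan-2-yl)silyl]oxy}octahydro-2H-inden-2-one | C=C1[C@@H]2[C@H](/C(=C/C)C(=O)[C@@H]2O[Si](C(C)C)(C(C)C)C(C)C)[C@@H](C(C)C)C[C@@H]1O | intermediate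
23 | (2E)-3-methylpent-2-enoic acid | CC/C(C)=C/C(=O)O | starting material
24 | (1R,3Z,3aR,4R,6S,7aS)-3-ethylidene-7-methylidene-2-oxo-4-(propan-2-yl)-1-{[tri(propan-2-yl)silyl]oxy}octahydro-1H-inden-6-yl (2E)-3-methylpent-2-enoate | C=C1[C@@H]2[C@H](/C(=C/C)C(=O)[C@@H]2O[Si](C(C)C)(C(C)C)C(C)C)[C@@H](C(C)C)C[C@@H]1OC(=O)/C=C(\C)CC | intermediate
25 | (1R,3Z,3aR,4R,6S,7aS)-3-ethylidene-1-hydroxy-7-methylidene-2-oxo-4-(propan-2-yl)octahydro-1H-inden-6-yl (2E)-3-methylpent-2-enoate | C=C1[C@@H]2[C@H](/C(=C/C)C(=O)[C@@H]2O)[C@@H](C(C)C)C[C@@H]1OC(=O)/C=C(\C)CC | intermediate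
26 | (2R)-2-methylbutanoic acid | CC[C@@H](C)C(=O)O | starting material
27 | (1R,3Z,3aR,4R,6S,7aS)-3-ethylidene-7-methylidene-1-{[(2R)-2-methylbutanoyl]oxy}-2-oxo-4-(propan-2-yl)octahydro-1H-inden-6-yl (2E)-3-methylpent-2-enoate | C=C1[C@@H]2[C@H](/C(=C/C)C(=O)[C@@H]2OC(=O)[C@H](C)CC)[C@@H](C(C)C)C[C@@H]1OC(=O)/C=C(\C)CC | target

Total step count: 15. Longest linear sequence: 15 steps (from 1 and 2 to 27); the other starting materials 10, 14, 23 and 26 enter as bought.

Steps most likely to fail

1. Step 10 (key step). Transfer of methyl from zinc, or from a methylnickel species, to the aldehyde carbon may outrun oxidative cyclization. The terminal alkyne may also be zincated or oligomerised at nickel, and the C1 silyl group could shift to the new C2 alkoxide. The fallback sets out from ester 18 and comes back at enone 21, so that steps 9 to 11 are bypassed and no nickel is used. Syn-distannation of the ethynyl group (Me3SnSnMe3, Pd(PPh3)4, THF, 60 °C) should give the (Z)-1,2-bis(trimethylstannyl)ethenyl ester F1. Stille coupling of the less hindered terminal stannane with iodomethane (Pd2(dba)3, P(o-tol)3, CuCl, K2CO3, DMF) should give the (Z)-1-(trimethylstannyl)prop-1-enyl ester F2, with methyl cis to tin. Iododestannylation (I2, CH2Cl2, 0 °C) should give, with retention, the (Z)-1-iodoprop-1-enyl ester F3. Iodine–lithium exchange (t-BuLi, THF/pentane, −100 °C) and attack of the vinyllithium on the C2 ester (Parham-type cyclization) should then close the ring to 21 with the methyl still on the C2 side.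

2. Step 5. Topicity control at the aldehyde carbon may be lost if synclinal or closed arrangements compete with the antiperiplanar open one, which would give the C1 epimer; attack on the other face of C7a is a lesser worry. The fallback sets out from 13 and comes back at 18 and corrects C1 by inversion. The aldol is run as before, the epimers are separated and the unwanted (1S)-hydroxy keto ester F4 is carried on. Methylenation at C7 as in step 7 should give the (1S)-hydroxy methylidene ester F5. Mitsunobu reaction (4-nitrobenzoic acid, PPh3, DIAD, toluene, 0 °C) should give the (1R)-4-nitrobenzoate F6 by inversion at C1. K2CO3 in EtOH should remove the nitrobenzoate and the alkynyl silyl group to give the (1R)-hydroxy ethynyl ester F7, and TIPSOTf with 2,6-lutidine then gives 18.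

3. Step 7. Steric blocking of the C7 carbonyl by its two branched neighbours may stop methylene transfer from the zinc–titanium reagent, and prolonged exposure to the Lewis-acidic mixture may erode the silyl ethers. The fallback sets out from 16 and comes back at 17 by a Peterson olefination in two stages. Me3SiCH2Li with CeCl3 (THF, −78 °C) adds a small, weakly basic nucleophile to C7 to give the β-hydroxysilane F8, and KN(SiMe3)2 (THF, 0 °C) should trigger syn-elimination to 17.

Further compounds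
F1 | step 10 | ethyl (2R)-2-{(1S,3S,5R,6R)-6-[(Z)-1,2-bis(trimethylstannyl)ethenyl]-3-[(tert-butyldimethylsilyl)oxy]-2-methylidene-5-(propan-2-yl)cyclohexyl}-2-{[tri(propan-2-yl)silyl]oxy}acetate | C=C1[C@@H]([C@@H](O[Si](C(C)C)(C(C)C)C(C)C)C(=O)OCC)[C@H](/C(=C/[Sn](C)(C)C)[Sn](C)(C)C)[C@@H](C(C)C)C[C@@H]1O[Si](C)(C)C(C)(C)C
F2 | step 10 | ethyl (2R)-2-{(1S,3S,5R,6R)-3-[(tert-butyldimethylsilyl)oxy]-2-methylidene-5-(propan-2-yl)-6-[(Z)-1-(trimethylstannyl)prop-1-enyl]cyclohexyl}-2-{[tri(propan-2-yl)silyl]oxy}acetate | C=C1[C@@H]([C@@H](O[Si](C(C)C)(C(C)C)C(C)C)C(=O)OCC)[C@H](/C(=C/C)[Sn](C)(C)C)[C@@H](C(C)C)C[C@@H]1O[Si](C)(C)C(C)(C)C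
F3 | step 10 | ethyl (2R)-2-{(1S,3S,5R,6R)-3-[(tert-butyldimethylsilyl)oxy]-6-[(Z)-1-iodoprop-1-enyl]-2-methylidene-5-(propan-2-yl)cyclohexyl}-2-{[tri(propan-2-yl)silyl]oxy}acetate | C=C1[C@@H]([C@@H](O[Si](C(C)C)(C(C)C)C(C)C)C(=O)OCC)[C@H](/C(=C/C)I)[C@@H](C(C)C)C[C@@H]1O[Si](C)(C)C(C)(C)C
F4 | step 5 | ethyl (2S)-2-{(1R,3S,5R,6R)-3-[(tert-butyldimethylsilyl)oxy]-2-oxo-5-(propan-2-yl)-6-[(trimethylsilyl)ethynyl]cyclohexyl}-2-hydroxyacetate (C1 epimer of 15) | O=C1[C@@H]([C@H](O)C(=O)OCC)[C@H](C#C[Si](C)(C)C)[C@@H](C(C)C)C[C@@H]1O[Si](C)(C)C(C)(C)C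
F5 | step 5 | ethyl (2S)-2-{(1S,3S,5R,6R)-3-[(tert-butyldimethylsilyl)oxy]-2-methylidene-5-(propan-2-yl)-6-[(trimethylsilyl)ethynyl]cyclohexyl}-2-hydroxyacetate | C=C1[C@@H]([C@H](O)C(=O)OCC)[C@H](C#C[Si](C)(C)C)[C@@H](C(C)C)C[C@@H]1O[Si](C)(C)C(C)(C)C
F6 | step 5 | (1R)-1-{(1S,3S,5R,6R)-3-[(tert-butyldimethylsilyl)oxy]-2-methylidene-5-(propan-2-yl)-6-[(trimethylsilyl)ethynyl]cyclohexyl}-2-ethoxy-2-oxoethyl 4-nitrobenzoate | C=C1[C@@H]([C@@H](OC(=O)c2ccc(cc2)[N+](=O)[O-])C(=O)OCC)[C@H](C#C[Si](C)(C)C)[C@@H](C(C)C)C[C@@H]1O[Si](C)(C)C(C)(C)C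
F7 | step 5 | ethyl (2R)-2-{(1S,3S,5R,6R)-3-[(tert-butyldimethylsilyl)oxy]-6-ethynyl-2-methylidene-5-(propan-2-yl)cyclohexyl}-2-hydroxyacetate | C=C1[C@@H]([C@@H](O)C(=O)OCC)[C@H](C#C)[C@@H](C(C)C)C[C@@H]1O[Si](C)(C)C(C)(C)C
F8 | step 7 | ethyl (2R)-2-{(1R,3S,5R,6R)-3-[(tert-butyldimethylsilyl)oxy]-2-hydroxy-5-(propan-2-yl)-6-[(trimethylsilyl)ethynyl]-2-[(trimethylsilyl)methyl]cyclohexyl}-2-{[tri(propan-2-yl)silyl]oxy}acetate (configuration at the new carbinol carbon C7 open) | C[Si](C)(C)CC1(O)[C@@H]([C@@H](O[Si](C(C)C)(C(C)C)C(C)C)C(=O)OCC)[C@H](C#C[Si](C)(C)C)[C@@H](C(C)C)C[C@@H]1O[Si](C)(C)C(C)(C)C
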